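## The problem

The target is a trans-fused decalin in labdane numbering (ring A: C1–C5 and C10; ring B: C5–C10). It has two quaternary carbons flanking the C5 methine: C4, with an axial methyl (C19) and an equatorial acetoxymethyl group (C18), and C10, with the angular methyl C20. The fourth stereocentre, C9, carries the (E)-3-methylpent-2-enoate chain in the equatorial position. Ring B contains a conjugated 6,8(17)-diene, and C3 carries no oxygen, so an epoxide-initiated cyclisation would leave a hydroxyl to remove. C4 is the only centre that can be made before any ring exists; once fixed it must dictate C5 and C10, whose trans relationship can be locked by alkene geometry. C9 is best set last, under the influence of the axial C20 methyl, because it can only be adjusted while C8 is still a carbonyl. The exocyclic diene is sensitive to acid, and the methyl enoate and primary acetate do not survive hydride, organolithium or strong base, so these groups belong at the end. The enabling feature is that the ring-fusion bond C5–C10 can be the E double bond of an open chain in which C10 already carries C20 and C9. A three-carbon electrophile C6–C7–C8 on C9 and a two-carbon nucleophile C1=C2 reached from C4 through C3 then close ring B at C5–C6 and ring A at C1–C10, and C8 emerges as the ketone that later gives both the 8(17)-methylene and the 6,7-alkene.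

## Retrosynthesis

**Ester groups last.** Target 33 is traced to alcohol 32 and its silyl ether 31 by cutting the acyl–O bond at C18. An acetate would not survive the hydride, enolate and Lewis-acid steps, whereas a bulky silyl ether does and is also the group that steers the cyclisation. The skeleton is unchanged; the forward steps need a fluoride source that spares the methyl enoate.

**Enoate from an alkyne.** In 31 the C13–C16 and C14–C15 bonds are cut together, giving terminal alkyne 29. A syn carbometalation followed by acylation fixes the E geometry by mechanism, which olefination of a C13 methyl ketone would not. Precursor 29 has lost the ester and the trisubstituted alkene; the forward reaction must ignore the ring diene.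

**Exocyclic methylene.** Cutting C8=C17 in 29 gives enone 28. Placing this before the enoate removes the only carbonyl that could let C9 epimerise. The forward methylenation must be non-basic, because C9 of 28 is α to the ketone.

**Side chain and C9.** In 28 the C11–C12 bond and the C9–H bond are disconnected, giving the cross-conjugated exo-methylene dienone 25 and the three-carbon stannane 26. The more obvious cut, C9–C11 by enolate alkylation, would put the chain on the face away from C20, which is the wrong epimer. Base equilibration in a 6-en-8-one cannot be relied on to correct it, because the axial and equatorial epimers are close in energy there. With C11 already attached as an sp2 carbon, the last event at C9 is protonation from that same open face, which leaves the chain equatorial. Precursor 25 has no C9 stereocentre and no side chain.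

**Ring B unsaturation.** Dienone 25 goes back to enone 22 (cut C9=C11), 22 to saturated ketone 20 (cut the C6=C7 π bond, via enol silane 21), and 20 to the ring A alkene 19. Dehydrogenation can only go towards C6 because C10 is quaternary, and once C6=C7 is in place C9 is the only enolisable position. Both regiochemical questions are therefore settled by the skeleton.

**Key disconnection.** In 19 the bonds C5–C6 and C1–C10 are cut, opening both rings to the acyclic vinyl ketal 17. The biogenetic cuts (C4–C5 and C9–C10) need a cation at C4, which means an epoxide, a C3 oxygen to delete, and C4 stereochemistry taken from the geometry of an oxygenated alkene terminus. Here C4 is a preformed stereocentre outside the reacting π-system, C3 is never oxidised, and the electrophile leaves exactly the C8 carbonyl required. Precursor 17 has no ring and one stereocentre. The forward reaction must ionise the ketal to a 1-alkoxyallyl cation, close two six-membered rings through chairs on opposite faces of the C5=C10 alkene, and terminate cleanly at a Z-vinylsilane.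

**Initiator.** Ketal 17 is traced to 1-alkoxyallene 16 (cut the two C8–O ketal bonds) and 16 to allylic bromide 14 plus the allene 15 (cut C8–C9). Compound 15 serves as an acyl-anion reagent for a propenoyl unit. This avoids handling a free β,γ-unsaturated vinyl ketone, which would move into conjugation or polymerise. The forward step needs a weak acid and a 1,2-diol so that the cation is trapped at oxygen before it can cyclise.

**Chain.** Bromide 14 goes back through allylic alcohol 13 and enoate 12 to aldehyde 10 and the stabilised ylide 11 (cut C5=C10). A stabilised α-methyl ylide is the most reliable way to an E trisubstituted alkene next to a quaternary carbon, and this geometry is what becomes the trans ring fusion.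

**C4.** Aldehyde 10 is traced through alcohol 9, Z-vinylsilane 8, silylalkyne 7, hydroxy ester 6 and half-ester 4 to the prochiral diester 3, made from 1 and 2 (cut C3–C4). The four different groups on C4 come from one alkylation and one desymmetrisation of a malonate. The two carboxyl carbons become C5 and C18, so either sense of desymmetrisation can be used.

## Roads not taken

**Alternative 1:** dearomatisation by a metal carbene. The cut is C9–C10. The phenolic diazoketone A1 would be decomposed by a chiral dirhodium tetracarboxylate, Rh2(O2CR)4; the carbene carbon C9 alkylates the methyl-bearing para carbon C10 and gives dienedione A2 with ring B closed and C10 quaternary.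
- Merits: A1 is a flat aromatic compound reachable in a few steps. The quaternary C10 is set by a catalyst, not carried from an early centre. A2 already has the C8 ketone. This road would very probably reach a bicyclic intermediate in fewer steps than the 13 needed to reach 19.
- Weak points: A2 has no stereocentre at C4 or C5 and an unwanted carbonyl at C3. Ring A would still need conjugate reduction, reductive hydroxymethylation at C4, protection, and deoxygenation at C3, while two ketones are told apart. The carbene step competes with arene cyclopropanation and ring expansion and with O–H insertion, and enantiocontrol at a fully substituted arene carbon with an acceptor-only carbene is not secure.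
- Comparison: against the shorter opening, the chosen plan offers 19 with C4, C5 and C10 all set and ring A at the final oxidation level apart from one alkene.

**Alternative 2:** Claisen ring contraction. The cut is C4–C5. After enolisation and O-silylation, δ-lactone A3 (carbonyl C6, ring oxygen on C2) would rearrange on heating; C4–C5 forms as C2–O breaks, and the cyclohexene acid A4 results with C4, C5 and C10 in place.
- Merits: the relation between C4 and C5 comes from a bicyclic, boat-like sigmatropic transition state. That is inherently more dependable than the steric preference between methyl and silyloxymethyl on which the chosen plan relies, and in this respect the alternative is better.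
- Weak points: A3 needs two separately made stereocentres (quaternary C10 and the carbinol C2) and a Z trisubstituted alkene. The new bond joins a fully substituted alkene carbon to a carbon next to quaternary C10, with the silyloxymethyl group pointing into the lactone ring. Ring B must still be closed from the C6 acid and a methyl ketone, which leaves oxygen at C6 to remove.
- Comparison: the chosen plan makes both rings and both new centres in one step from a precursor with a single stereocentre.

**Alternative 3:** Stetter ring closure. The cut is C8–C9. An N-heterocyclic carbene from a triazolium salt would turn the C8 aldehyde of the cyclohexane A5 into an acyl-anion equivalent that adds to C9 of the enoate on C10, giving keto ester A6.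
- Merits: ring B closes with two side-chain carbons already on C9, and C9 sits next to a ketone in a saturated ring, where base equilibration reliably favours the equatorial chain. The later dehydrogenation can only go towards C6. On the C9 question this road is better than the chosen one, which needs a Mannich methylenation and a conjugate addition to reach the same point.
- Weak points: A5 is already a ring A with three contiguous stereocentres, two of them quaternary, so the hardest part of the target is left unsolved. The conjugate acceptor carbon is attached to a quaternary centre, which is unfavourable for an intramolecular Stetter reaction.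
- Comparison: the chosen plan spends its key step on exactly the part that A5 takes for granted.

Key step: step 13

Assumption: pig liver esterase is taken to hydrolyse the ester group that leaves the (R)-half-ester 4; if it gives the (S)-acid instead, reduction of the ester with LiBH4 followed by O-methylation of the acid leads to the same hydroxy ester 6.

## Steps

Step 1
Reactants: 1 dimethyl 2-methylpropanedioate; 2 3-bromo-1-(trimethylsilyl)prop-1-yne
Product: 3 dimethyl 2-methyl-2-[3-(trimethylsilyl)prop-2-yn-1-yl]propanedioate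
Conditions: NaH, THF, 0 °C → rt
Reagents that add atoms: none
Why: Malonate alkylation (SN2) of the sodium enolate of 1 with the propargylic bromide; the silyl cap suppresses allene formation and later directs the semi-reduction. No stereocentre is formed; the two ester groups are enantiotopic.

Step 2
Reactants: 3 dimethyl 2-methyl-2-[3-(trimethylsilyl)prop-2-yn-1-yl]propanedioate
Product: 4 (2R)-3-methoxy-2-methyl-3-oxo-2-[3-(trimethylsilyl)prop-2-yn-1-yl]propanoic acid
Conditions: pig liver esterase, phosphate buffer (pH 7.5), 10% DMSO, NaOH (pH-stat), rt; then HCl to pH 2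
Reagents that add atoms: water (O)
Why: Enzymatic desymmetrisation: the esterase hydrolyses one of the two enantiotopic methyl esters of a 2-methyl-2-alkylmalonate and so creates the C4 quaternary centre. The enantiomeric purity can be raised by crystallising an amine salt of 4.

Step 3
Reactants: 4 (2R)-3-methoxy-2-methyl-3-oxo-2-[3-(trimethylsilyl)prop-2-yn-1-yl]propanoic acid
Product: 6 methyl (2R)-2-(hydroxymethyl)-2-methyl-5-(trimethylsilyl)pent-4-ynoate, via acid chloride 5 (not isolated)
Conditions: (COCl)2, DMF (cat.), CH2Cl2, 0 °C → rt; then NaBH4, THF, 0 °C → rt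
Reagents that add atoms: none
Why: Acyl chloride formation and borohydride reduction: NaBH4 reduces the acid chloride far faster than the methyl ester and, unlike borane, leaves the silylalkyne alone. The quaternary centre has no α-hydrogen and cannot epimerise.

Step 4
Reactants: 6 methyl (2R)-2-(hydroxymethyl)-2-methyl-5-(trimethylsilyl)pent-4-ynoate
Product: 7 methyl (2R)-2-{[(tert-butyldiphenylsilyl)oxy]methyl}-2-methyl-5-(trimethylsilyl)pent-4-ynoate
Conditions: t-BuPh2SiCl, imidazole, DMF, rt
Reagents that add atoms: tert-butyl(chloro)diphenylsilane (CC(C)(C)[Si](Cl)(c1ccccc1)c1ccccc1)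
Why: Standard silylation of a primary alcohol. The bulky silyl group survives hydride, organolithium and SnCl4 and is the large group on C4 that directs the key step.

Step 5
Reactants: 7 methyl (2R)-2-{[(tert-butyldiphenylsilyl)oxy]methyl}-2-methyl-5-(trimethylsilyl)pent-4-ynoate
Product: 8 methyl (2R,4Z)-2-{[(tert-butyldiphenylsilyl)oxy]methyl}-2-methyl-5-(trimethylsilyl)pent-4-enoate
Conditions: H2 (1 atm), Ni(OAc)2·4H2O/NaBH4 (nickel boride), H2NCH2CH2NH2, EtOH, rt
Reagents that add atoms: none
Why: Syn semi-hydrogenation of a 1-silylalkyne over amine-poisoned nickel boride gives the Z-vinylsilane. The Z geometry is required for the endocyclic ipso closure in step 13.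

Step 6
Reactants: 8 methyl (2R,4Z)-2-{[(tert-butyldiphenylsilyl)oxy]methyl}-2-methyl-5-(trimethylsilyl)pent-4-enoate
Product: 9 (2S,4Z)-2-{[(tert-butyldiphenylsilyl)oxy]methyl}-2-methyl-5-(trimethylsilyl)pent-4-en-1-ol
Conditions: i-Bu2AlH, CH2Cl2, −78 → 0 °C; aq. potassium sodium tartrate
Reagents that add atoms: none
Why: Hydride reduction of the neopentyl methyl ester to the primary alcohol; the vinylsilane and silyl ether are inert at low temperature. The descriptor changes from R to S only because the priorities change.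

Step 7
Reactants: 9 (2S,4Z)-2-{[(tert-butyldiphenylsilyl)oxy]methyl}-2-methyl-5-(trimethylsilyl)pent-4-en-1-ol
Product: 10 (2R,4Z)-2-{[(tert-butyldiphenylsilyl)oxy]methyl}-2-methyl-5-(trimethylsilyl)pent-4-enal
Conditions: Dess–Martin periodinane, CH2Cl2, 0 °C → rt
Reagents that add atoms: none
Why: Dess–Martin oxidation to the aldehyde; the α-carbon is quaternary, so neither enolisation nor epimerisation is possible.

Step 8
Reactants: 10 (2R,4Z)-2-{[(tert-butyldiphenylsilyl)oxy]methyl}-2-methyl-5-(trimethylsilyl)pent-4-enal; 11 ethyl 2-(triphenyl-λ5-phosphanylidene)propanoate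
Product: 12 ethyl (2E,4S,6Z)-4-{[(tert-butyldiphenylsilyl)oxy]methyl}-2,4-dimethyl-7-(trimethylsilyl)hepta-2,6-dienoate
Conditions: toluene, 110 °C
Reagents that add atoms: none
Why: Wittig reaction of a stabilised α-methyl ylide gives the E trisubstituted enoate. This alkene is the future C5–C10 bond, and its E geometry later becomes the trans ring fusion.

Step 9
Reactants: 12 ethyl (2E,4S,6Z)-4-{[(tert-butyldiphenylsilyl)oxy]methyl}-2,4-dimethyl-7-(trimethylsilyl)hepta-2,6-dienoate
Product: 13 (2E,4S,6Z)-4-{[(tert-butyldiphenylsilyl)oxy]methyl}-2,4-dimethyl-7-(trimethylsilyl)hepta-2,6-dien-1-ol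
Conditions: i-Bu2AlH, CH2Cl2, −78 °C; aq. potassium sodium tartrate
Reagents that add atoms: none
Why: 1,2-Reduction of the enoate to the allylic alcohol without change of alkene geometry.

Step 10
Reactants: 13 (2E,4S,6Z)-4-{[(tert-butyldiphenylsilyl)oxy]methyl}-2,4-dimethyl-7-(trimethylsilyl)hepta-2,6-dien-1-ol
Product: 14 (2E,4S,6Z)-1-bromo-4-{[(tert-butyldiphenylsilyl)oxy]methyl}-2,4-dimethyl-7-(trimethylsilyl)hepta-2,6-diene
Conditions: CBr4, PPh3, 2,6-lutidine, CH2Cl2, 0 °C
Reagents that add atoms: tetrabromomethane (BrC(Br)(Br)Br)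
Why: Appel bromination converts the primary allylic alcohol into the bromide by SN2 displacement without allylic transposition; the buffer protects the vinylsilane from HBr.

Step 11
Reactants: 14 (2E,4S,6Z)-1-bromo-4-{[(tert-butyldiphenylsilyl)oxy]methyl}-2,4-dimethyl-7-(trimethylsilyl)hepta-2,6-diene; 15 1-methoxypropa-1,2-diene
Product: 16 (5E,7S,9Z)-7-{[(tert-butyldiphenylsilyl)oxy]methyl}-3-methoxy-5,7-dimethyl-10-(trimethylsilyl)deca-1,2,5,9-tetraene
Conditions: 15, n-BuLi, THF, −40 °C; then 14, −78 → −20 °C
Reagents that add atoms: none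
Why: α-Lithiated methoxyallene is an acyl-anion equivalent of a propenoyl group. SN2 alkylation at the primary allylic bromide forms C8–C9 and brings in C6–C8 in one step, without a free β,γ-unsaturated vinyl ketone.

Step 12
Reactants: 16 (5E,7S,9Z)-7-{[(tert-butyldiphenylsilyl)oxy]methyl}-3-methoxy-5,7-dimethyl-10-(trimethylsilyl)deca-1,2,5,9-tetraene
Product: 17 2-[(2E,4S,6Z)-4-{[(tert-butyldiphenylsilyl)oxy]methyl}-2,4-dimethyl-7-(trimethylsilyl)hepta-2,6-dien-1-yl]-2-ethenyl-1,3-dioxolane
Conditions: HOCH2CH2OH (5 equiv), PPTS (cat.), 4 Å sieves, CH2Cl2, 0 °C → rt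
Reagents that add atoms: ethane-1,2-diol (OCCO)
Why: Acid-catalysed addition of an alcohol to a 1-alkoxyallene: protonation of the central allene carbon gives the alkoxyallyl cation, the diol captures it at C8, and intramolecular exchange of methoxide closes the dioxolane. With a weak acid and excess diol the cation should be trapped at oxygen much faster than it can cyclise.

Step 13
Reactants: 17 2-[(2E,4S,6Z)-4-{[(tert-butyldiphenylsilyl)oxy]methyl}-2,4-dimethyl-7-(trimethylsilyl)hepta-2,6-dien-1-yl]-2-ethenyl-1,3-dioxolane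
Product: 19 (4aS,5S,8aR)-5-{[(tert-butyldiphenylsilyl)oxy]methyl}-5,8a-dimethyl-3,4,4a,5,6,8a-hexahydronaphthalen-2(1H)-one, via hydroxyethyl enol ether 18 (not isolated)
Conditions: SnCl4 (2 equiv), 2,6-di-tert-butyl-4-methylpyridine (0.2 equiv), CH2Cl2, −78 → −40 °C; then 1 M HCl, THF, rt
Reagents that add atoms: water (O)
Why: SnCl4 binds one dioxolane oxygen and reversibly ionises C8–O to the 1-alkoxyallyl cation C6–C7–C8, whose s-cis form alone can react. Ring B closes in a 6-endo mode: C5 of the E-alkene attacks the unsubstituted allyl terminus C6 (attack at C8 would give a four-membered ring), the whole allyl unit ends up in the ring as the enol ether, and the charge passes in the Markovnikov sense to tertiary C10. Ring A closes by 6-endo ipso attack of the vinylsilane carbon C1 on C10; the Z geometry lets the C–Si bond stabilise the C2 cation, and loss of silicon to chloride leaves only the C1=C2 alkene. The closest known reaction type is the Lewis-acid polyene cyclisation started by an allyl cation from an enone ketal and ended by a vinylsilane; here it is used with the allyl unit inside the first ring. C5 and C10 arise together by anti addition across the E C5=C10 alkene in a chair–chair array, which makes H5 and C20 trans. Their absolute sense is controlled by C4: the first closure is expected to be reversible (the tertiary cation can fragment back to the more stable alkoxyallyl cation), so the alkene face is chosen in the array in which ring A closes, where the C4 group forced axial lies 1,3-diaxial to C20. The selectivity needed is therefore facial; methyl pays less for the axial position than CH2OSi(t-Bu)Ph2, so the silyloxymethyl group goes equatorial, and the low temperature widens the gap. The ketal keeps C9 from enolising until the ring exists, and aqueous acid hydrolyses enol ether 18 to the C8 ketone.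

Step 14
Reactants: 19 (4aS,5S,8aR)-5-{[(tert-butyldiphenylsilyl)oxy]methyl}-5,8a-dimethyl-3,4,4a,5,6,8a-hexahydronaphthalen-2(1H)-one
Product: 20 (4aS,5S,8aS)-5-{[(tert-butyldiphenylsilyl)oxy]methyl}-5,8a-dimethyloctahydronaphthalen-2(1H)-one
Conditions: H2 (1 atm), 10% Pd/C, EtOAc, rt
Reagents that add atoms: none
Why: Heterogeneous hydrogenation of the cis-disubstituted ring A alkene, the only C=C bond in 19. No stereocentre is formed; the C10 descriptor changes only through priorities.

Step 15
Reactants: 20 (4aS,5S,8aS)-5-{[(tert-butyldiphenylsilyl)oxy]methyl}-5,8a-dimethyloctahydronaphthalen-2(1H)-one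
Product: 22 (4aS,5S,8aS)-5-{[(tert-butyldiphenylsilyl)oxy]methyl}-5,8a-dimethyl-4a,5,6,7,8,8a-hexahydronaphthalen-2(1H)-one, via silyl enol ether 21 (not isolated)
Conditions: LiN(i-Pr)2, THF, −78 °C; Me3SiCl; then Pd(OAc)2, MeCN, rt
Reagents that add atoms: none
Why: Saegusa–Ito oxidation: kinetic deprotonation takes the less hindered C7 hydrogen, and Pd(OAc)2 oxidises silyl enol ether 21 by β-hydride elimination from C6. An isomeric C8–C9 enol ether could not give an enone because C10 is quaternary.

Step 16
Reactants: 22 (4aS,5S,8aS)-5-{[(tert-butyldiphenylsilyl)oxy]methyl}-5,8a-dimethyl-4a,5,6,7,8,8a-hexahydronaphthalen-2(1H)-one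
Product: 25 (4aS,5S,8aR)-5-{[(tert-butyldiphenylsilyl)oxy]methyl}-5,8a-dimethyl-1-methylidene-4a,5,6,7,8,8a-hexahydronaphthalen-2(1H)-one, via Mannich base 23 (not isolated), via methiodide 24 (not isolated)
Conditions: LiN(i-Pr)2, THF, −78 °C; CH2=NMe2+ I−, −78 → 0 °C; then MeI, CH2Cl2, rt; then aq. NaHCO3, rt
Reagents that add atoms: N,N-dimethylmethaniminium iodide (C=[N+](C)C.[I-])
Why: Mannich methylenation: C9 is now the only enolisable position, so the lithium enolate adds to the iminium salt there; quaternisation and mild base expel trimethylamine (E1cB). The exocyclic C9=C11 bond cannot move into the ring because C10 is quaternary.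

Step 17
Reactants: 25 (4aS,5S,8aR)-5-{[(tert-butyldiphenylsilyl)oxy]methyl}-5,8a-dimethyl-1-methylidene-4a,5,6,7,8,8a-hexahydronaphthalen-2(1H)-one; 26 tributyl(propa-1,2-dien-1-yl)stannane
Product: 28 (1S,4aS,5S,8aR)-1-(but-3-yn-1-yl)-5-{[(tert-butyldiphenylsilyl)oxy]methyl}-5,8a-dimethyl-4a,5,6,7,8,8a-hexahydronaphthalen-2(1H)-one, via titanium enolate 27 (not isolated)
Conditions: TiCl4, CH2Cl2, −78 °C; then AcOH, THF, −78 °C
Reagents that add atoms: none
Why: Hosomi–Sakurai-type conjugate propargylation: the TiCl4-activated exocyclic enone is attacked at the unhindered terminus C11 by the allenylstannane in an SE2' sense, which delivers the but-3-ynyl chain and leaves the hindered ring enone alone. Kinetic protonation of titanium enolate 27 takes place on the face of C9 opposite the axial C20 methyl, so the chain ends up equatorial as in the target.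

Step 18
Reactants: 28 (1S,4aS,5S,8aR)-1-(but-3-yn-1-yl)-5-{[(tert-butyldiphenylsilyl)oxy]methyl}-5,8a-dimethyl-4a,5,6,7,8,8a-hexahydronaphthalen-2(1H)-one
Product: 29 (1R,4aS,5S,8aS)-1-(but-3-yn-1-yl)-5-{[(tert-butyldiphenylsilyl)oxy]methyl}-5,8a-dimethyl-2-methylidene-1,2,4a,5,6,7,8,8a-octahydronaphthalene
Conditions: Zn, CH2Br2, TiCl4, THF (reagent aged at 5 °C); then 28, CH2Cl2, 0 °C → rt
Reagents that add atoms: dibromomethane (BrCBr)
Why: Lombardo–Takai methylenation: the non-basic zinc/titanium reagent converts the hindered conjugated ketone into the exocyclic diene without enolising C9, which a basic phosphorus ylide could epimerise. From here on C9 is fixed.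

Step 19
Reactants: 29 (1R,4aS,5S,8aS)-1-(but-3-yn-1-yl)-5-{[(tert-butyldiphenylsilyl)oxy]methyl}-5,8a-dimethyl-2-methylidene-1,2,4a,5,6,7,8,8a-octahydronaphthalene
Product: 31 methyl (2E)-5-[(1R,4aS,5S,8aS)-5-{[(tert-butyldiphenylsilyl)oxy]methyl}-5,8a-dimethyl-2-methylidene-1,2,4a,5,6,7,8,8a-octahydronaphthalen-1-yl]-3-methylpent-2-enoate, via alkenylalane 30 (not isolated)
Conditions: AlMe3, Cp2ZrCl2 (cat.), CH2Cl2, 0 °C → rt; then ClCO2Me, 0 °C → rt
Reagents that add atoms: trimethylaluminium (C[Al](C)C); methyl chloroformate (COC(=O)Cl)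
Why: Zirconium-catalysed carboalumination (Negishi) adds methyl and aluminium syn across the terminal alkyne with methyl at C13. Alkenylalane 30 is acylated by the chloroformate with retention, so the E geometry of the enoate is fixed by mechanism.

Step 20
Reactants: 31 methyl (2E)-5-[(1R,4aS,5S,8aS)-5-{[(tert-butyldiphenylsilyl)oxy]methyl}-5,8a-dimethyl-2-methylidene-1,2,4a,5,6,7,8,8a-octahydronaphthalen-1-yl]-3-methylpent-2-enoate
Product: 32 methyl (2E)-5-[(1R,4aS,5S,8aS)-5-(hydroxymethyl)-5,8a-dimethyl-2-methylidene-1,2,4a,5,6,7,8,8a-octahydronaphthalen-1-yl]-3-methylpent-2-enoate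
Conditions: Bu4NF, AcOH, THF, rt → 40 °C
Reagents that add atoms: none
Why: Fluoride cleavage of the silyl ether; buffering with acetic acid protects the methyl ester and the diene from basic fluoride.

Step 21
Reactants: 32 methyl (2E)-5-[(1R,4aS,5S,8aS)-5-(hydroxymethyl)-5,8a-dimethyl-2-methylidene-1,2,4a,5,6,7,8,8a-octahydronaphthalen-1-yl]-3-methylpent-2-enoate
Product: 33 methyl (2E)-5-[(1R,4aS,5S,8aS)-5-(acetoxymethyl)-5,8a-dimethyl-2-methylidene-1,2,4a,5,6,7,8,8a-octahydronaphthalen-1-yl]-3-methylpent-2-enoate
Conditions: Ac2O, pyridine, DMAP (cat.), CH2Cl2, rt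
Reagents that add atoms: acetic anhydride (CC(=O)OC(C)=O)
Why: Acetylation of the primary neopentyl alcohol under nucleophilic catalysis gives the target; no stereocentre or alkene is touched.

## Compound list

1 | dimethyl 2-methylpropanedioate | COC(=O)C(C)C(=O)OC | starting material
2 | 3-bromo-1-(trimethylsilyl)prop-1-yne | C[Si](C)(C)C#CCBr | starting material
3 | dimethyl 2-methyl-2-[3-(trimethylsilyl)prop-2-yn-1-yl]propanedioate | COC(=O)C(C)(CC#C[Si](C)(C)C)C(=O)OC | intermediate
4 | (2R)-3-methoxy-2-methyl-3-oxo-2-[3-(trimethylsilyl)prop-2-yn-1-yl]propanoic acid | COC(=O)[C@@](C)(C(=O)O)CC#C[Si](C)(C)C | intermediate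
5 | methyl (2S)-2-(chlorocarbonyl)-2-methyl-5-(trimethylsilyl)pent-4-ynoate | COC(=O)[C@@](C)(C(=O)Cl)CC#C[Si](C)(C)C | intermediate (not isolated)
6 | methyl (2R)-2-(hydroxymethyl)-2-methyl-5-(trimethylsilyl)pent-4-ynoate | COC(=O)[C@@](C)(CO)CC#C[Si](C)(C)C | intermediate
7 | methyl (2R)-2-{[(tert-butyldiphenylsilyl)oxy]methyl}-2-methyl-5-(trimethylsilyl)pent-4-ynoate | COC(=O)[C@@](C)(CO[Si](c1ccccc1)(c1ccccc1)C(C)(C)C)CC#C[Si](C)(C)C | intermediate
8 | methyl (2R,4Z)-2-{[(tert-butyldiphenylsilyl)oxy]methyl}-2-methyl-5-(trimethylsilyl)pent-4-enoate | COC(=O)[C@@](C)(CO[Si](c1ccccc1)(c1ccccc1)C(C)(C)C)C/C=C\[Si](C)(C)C | intermediate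
9 | (2S,4Z)-2-{[(tert-butyldiphenylsilyl)oxy]methyl}-2-methyl-5-(trimethylsilyl)pent-4-en-1-ol | OC[C@@](C)(CO[Si](c1ccccc1)(c1ccccc1)C(C)(C)C)C/C=C\[Si](C)(C)C | intermediate
10 | (2R,4Z)-2-{[(tert-butyldiphenylsilyl)oxy]methyl}-2-methyl-5-(trimethylsilyl)pent-4-enal | O=C[C@@](C)(CO[Si](c1ccccc1)(c1ccccc1)C(C)(C)C)C/C=C\[Si](C)(C)C | intermediate
11 | ethyl 2-(triphenyl-λ5-phosphanylidene)propanoate | CCOC(=O)C(C)=P(c1ccccc1)(c1ccccc1)c1ccccc1 | starting material
12 | ethyl (2E,4S,6Z)-4-{[(tert-butyldiphenylsilyl)oxy]methyl}-2,4-dimethyl-7-(trimethylsilyl)hepta-2,6-dienoate | CCOC(=O)/C(C)=C/[C@@](C)(CO[Si](c1ccccc1)(c1ccccc1)C(C)(C)C)C/C=C\[Si](C)(C)C | intermediate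
13 | (2E,4S,6Z)-4-{[(tert-butyldiphenylsilyl)oxy]methyl}-2,4-dimethyl-7-(trimethylsilyl)hepta-2,6-dien-1-ol | OC/C(C)=C/[C@@](C)(CO[Si](c1ccccc1)(c1ccccc1)C(C)(C)C)C/C=C\[Si](C)(C)C | intermediate
14 | (2E,4S,6Z)-1-bromo-4-{[(tert-butyldiphenylsilyl)oxy]methyl}-2,4-dimethyl-7-(trimethylsilyl)hepta-2,6-diene | BrC/C(C)=C/[C@@](C)(CO[Si](c1ccccc1)(c1ccccc1)C(C)(C)C)C/C=C\[Si](C)(C)C | intermediate
15 | 1-methoxypropa-1,2-diene | COC=C=C | starting material
16 | (5E,7S,9Z)-7-{[(tert-butyldiphenylsilyl)oxy]methyl}-3-methoxy-5,7-dimethyl-10-(trimethylsilyl)deca-1,2,5,9-tetraene | C=C=C(OC)C/C(C)=C/[C@@](C)(CO[Si](c1ccccc1)(c1ccccc1)C(C)(C)C)C/C=C\[Si](C)(C)C | intermediate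
17 | 2-[(2E,4S,6Z)-4-{[(tert-butyldiphenylsilyl)oxy]methyl}-2,4-dimethyl-7-(trimethylsilyl)hepta-2,6-dien-1-yl]-2-ethenyl-1,3-dioxolane | C=CC1(OCCO1)C/C(C)=C/[C@@](C)(CO[Si](c2ccccc2)(c2ccccc2)C(C)(C)C)C/C=C\[Si](C)(C)C | intermediate
18 | 2-{[(4aS,5S,8aR)-5-{[(tert-butyldiphenylsilyl)oxy]methyl}-5,8a-dimethyl-1,4,4a,5,6,8a-hexahydronaphthalen-2-yl]oxy}ethan-1-ol (present as its tin alkoxide) | OCCOC1=CC[C@@H]2[C@@](C)(CO[Si](c3ccccc3)(c3ccccc3)C(C)(C)C)CC=C[C@@]2(C)C1 | intermediate (not isolated)
19 | (4aS,5S,8aR)-5-{[(tert-butyldiphenylsilyl)oxy]methyl}-5,8a-dimethyl-3,4,4a,5,6,8a-hexahydronaphthalen-2(1H)-one | O=C1CC[C@@H]2[C@@](C)(CO[Si](c3ccccc3)(c3ccccc3)C(C)(C)C)CC=C[C@@]2(C)C1 | intermediate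
20 | (4aS,5S,8aS)-5-{[(tert-butyldiphenylsilyl)oxy]methyl}-5,8a-dimethyloctahydronaphthalen-2(1H)-one | O=C1CC[C@@H]2[C@@](C)(CO[Si](c3ccccc3)(c3ccccc3)C(C)(C)C)CCC[C@@]2(C)C1 | intermediate
21 | {[(4aS,5S,8aS)-5-{[(tert-butyldiphenylsilyl)oxy]methyl}-5,8a-dimethyl-1,4,4a,5,6,7,8,8a-octahydronaphthalen-2-yl]oxy}trimethylsilane | C[Si](C)(C)OC1=CC[C@@H]2[C@@](C)(CO[Si](c3ccccc3)(c3ccccc3)C(C)(C)C)CCC[C@@]2(C)C1 | intermediate (not isolated)
22 | (4aS,5S,8aS)-5-{[(tert-butyldiphenylsilyl)oxy]methyl}-5,8a-dimethyl-4a,5,6,7,8,8a-hexahydronaphthalen-2(1H)-one | O=C1C=C[C@@H]2[C@@](C)(CO[Si](c3ccccc3)(c3ccccc3)C(C)(C)C)CCC[C@@]2(C)C1 | intermediate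
23 | (4aS,5S,8aR)-5-{[(tert-butyldiphenylsilyl)oxy]methyl}-1-[(dimethylamino)methyl]-5,8a-dimethyl-4a,5,6,7,8,8a-hexahydronaphthalen-2(1H)-one (C1 epimers) | O=C1C=C[C@@H]2[C@@](C)(CO[Si](c3ccccc3)(c3ccccc3)C(C)(C)C)CCC[C@@]2(C)C1CN(C)C | intermediate (not isolated)
24 | {[(4aS,5S,8aR)-5-{[(tert-butyldiphenylsilyl)oxy]methyl}-5,8a-dimethyl-2-oxo-1,2,4a,5,6,7,8,8a-octahydronaphthalen-1-yl]methyl}trimethylazanium iodide (C1 epimers) | O=C1C=C[C@@H]2[C@@](C)(CO[Si](c3ccccc3)(c3ccccc3)C(C)(C)C)CCC[C@@]2(C)C1C[N+](C)(C)C.[I-] | intermediate (not isolated)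
25 | (4aS,5S,8aR)-5-{[(tert-butyldiphenylsilyl)oxy]methyl}-5,8a-dimethyl-1-methylidene-4a,5,6,7,8,8a-hexahydronaphthalen-2(1H)-one | O=C1C=C[C@@H]2[C@@](C)(CO[Si](c3ccccc3)(c3ccccc3)C(C)(C)C)CCC[C@@]2(C)C1=C | intermediate
26 | tributyl(propa-1,2-dien-1-yl)stannane | C=C=C[Sn](CCCC)(CCCC)CCCC | starting material
27 | {[(4aS,5S,8aR)-1-(but-3-yn-1-yl)-5-{[(tert-butyldiphenylsilyl)oxy]methyl}-5,8a-dimethyl-4a,5,6,7,8,8a-hexahydronaphthalen-2-yl]oxy}trichlorotitanium | Cl[Ti](Cl)(Cl)OC=1C=C[C@@H]2[C@@](C)(CO[Si](c3ccccc3)(c3ccccc3)C(C)(C)C)CCC[C@@]2(C)C=1CCC#C | intermediate (not isolated)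
28 | (1S,4aS,5S,8aR)-1-(but-3-yn-1-yl)-5-{[(tert-butyldiphenylsilyl)oxy]methyl}-5,8a-dimethyl-4a,5,6,7,8,8a-hexahydronaphthalen-2(1H)-one | O=C1C=C[C@@H]2[C@@](C)(CO[Si](c3ccccc3)(c3ccccc3)C(C)(C)C)CCC[C@@]2(C)[C@@H]1CCC#C | intermediate
29 | (1R,4aS,5S,8aS)-1-(but-3-yn-1-yl)-5-{[(tert-butyldiphenylsilyl)oxy]methyl}-5,8a-dimethyl-2-methylidene-1,2,4a,5,6,7,8,8a-octahydronaphthalene | C=C1C=C[C@@H]2[C@@](C)(CO[Si](c3ccccc3)(c3ccccc3)C(C)(C)C)CCC[C@@]2(C)[C@@H]1CCC#C | intermediate
30 | {(1E)-4-[(1R,4aS,5S,8aS)-5-{[(tert-butyldiphenylsilyl)oxy]methyl}-5,8a-dimethyl-2-methylidene-1,2,4a,5,6,7,8,8a-octahydronaphthalen-1-yl]-2-methylbut-1-en-1-yl}dimethylalumane | C=C1C=C[C@@H]2[C@@](C)(CO[Si](c3ccccc3)(c3ccccc3)C(C)(C)C)CCC[C@@]2(C)[C@@H]1CC/C(C)=C/[Al](C)C | intermediate (not isolated)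
31 | methyl (2E)-5-[(1R,4aS,5S,8aS)-5-{[(tert-butyldiphenylsilyl)oxy]methyl}-5,8a-dimethyl-2-methylidene-1,2,4a,5,6,7,8,8a-octahydronaphthalen-1-yl]-3-methylpent-2-enoate | C=C1C=C[C@@H]2[C@@](C)(CO[Si](c3ccccc3)(c3ccccc3)C(C)(C)C)CCC[C@@]2(C)[C@@H]1CC/C(C)=C/C(=O)OC | intermediate
32 | methyl (2E)-5-[(1R,4aS,5S,8aS)-5-(hydroxymethyl)-5,8a-dimethyl-2-methylidene-1,2,4a,5,6,7,8,8a-octahydronaphthalen-1-yl]-3-methylpent-2-enoate | C=C1C=C[C@@H]2[C@@](C)(CO)CCC[C@@]2(C)[C@@H]1CC/C(C)=C/C(=O)OC | intermediate
33 | methyl (2E)-5-[(1R,4aS,5S,8aS)-5-(acetoxymethyl)-5,8a-dimethyl-2-methylidene-1,2,4a,5,6,7,8,8a-octahydronaphthalen-1-yl]-3-methylpent-2-enoate (CNP0148290.1) | C=C1C=C[C@@H]2[C@@](C)(COC(C)=O)CCC[C@@]2(C)[C@@H]1CC/C(C)=C/C(=O)OC | target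

## Step count and least certain steps

Total: 21 steps. Longest linear sequence: 21 steps (from 1; compounds 2, 11, 15 and 26 are purchased).

**Step 13 (key step).**
- What may go wrong: the cascade stops after ring B. The tertiary C10 cation, crowded by the C4 quaternary centre, may lose a proton or revert before the weakly nucleophilic vinylsilane attacks. Once ring A closure is no longer part of the selectivity-determining event, the facial control from C4 is lost as well.
- Fallback (from 17, back at 19): the two rings are closed in separate operations. Ionisation of 17 with SnCl4 in the presence of a full equivalent of 2,6-di-tert-butyl-4-methylpyridine, then aqueous HCl and DBU, is directed to the conjugated monocyclic enone (4S)-4-[(2S,4Z)-1-{[tert-butyldiphenylsilyl]oxy}-2-methyl-5-(trimethylsilyl)pent-4-en-2-yl]-3-methylcyclohex-2-en-1-one F1 (proton loss from C10, hydrolysis of the dienol ether, conjugation). Copper-catalysed 1,4-addition of CH2=CHMgBr (CuBr·SMe2, Me3SiCl, THF, −78 °C) anti to the bulky C5 substituent sets C10 and gives the 3-ethenyl-3-methylcyclohexanone F2. Ring-closing metathesis between the new vinyl group and the Z-vinylsilane (second-generation Hoveyda–Grubbs catalyst, toluene, 80 °C; silicon leaves as trimethyl(vinyl)silane) forms the C1=C2 bond and returns 19.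

**Step 12.**
- What may go wrong: ionisation of the product under the acid that forms it. The vinyl ketal is itself the cation precursor, so conjugate addition of the diol at C6 or premature cyclisation can compete.
- Fallback (from 16, back at 17): the vinyl group is kept masked while the ketal is made. Hydrolysis of 16 with dilute oxalic acid in the presence of benzeneselenol traps the enone as the β-selanyl ketone (5E,7S,9Z)-7-{[(tert-butyldiphenylsilyl)oxy]methyl}-5,7-dimethyl-1-(phenylselanyl)-10-(trimethylsilyl)deca-5,9-dien-3-one F3. This saturated ketone is ketalised with 1,2-bis(trimethylsilyloxy)ethane and catalytic Me3SiOTf at −78 °C to the 2-[2-(phenylselanyl)ethyl]-1,3-dioxolane F4, from which no allyl cation can form. Oxidation with H2O2/pyridine and selenoxide syn-elimination at room temperature then unveil the C6=C7 bond under neutral conditions and give 17.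

**Step 17.**
- What may go wrong: competing 1,2-addition or transfer of an allenyl instead of a propargyl group, and non-selective protonation of the enolate at C9.
- Fallback (from 25, back at 31): the more reliable allylsilane is used and the chain is finished by oxidation and olefination. Hosomi–Sakurai addition of allyltrimethylsilane (TiCl4, CH2Cl2, −78 °C) with the same cold protonation gives the but-3-enyl ketone F5. Methylenation as in step 18 gives the triene F6. Wacker oxidation (PdCl2, CuCl, O2, DMF/H2O) of the only monosubstituted alkene gives the methyl ketone F7. Horner–Wadsworth–Emmons reaction with trimethyl phosphonoacetate (NaH, THF) gives 31 after removal of the minor Z isomer. The price is the loss of mechanism-based E control.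

**Step 19.**
- What may go wrong: Lewis-acid-induced isomerisation or oligomerisation of the conjugated exocyclic diene by the aluminium and zirconium species, or incomplete carbometalation.
- Fallback (from 29, back at 31): the carbons are added in the opposite order. Deprotonation of 29 (n-BuLi, THF, −78 °C) and acylation with ClCO2Me give the ynoate F8. Anti addition of benzenethiol (NaOMe cat., MeOH) gives the (Z)-3-(phenylsulfanyl) enoate F9. Copper-mediated substitution of the sulfanyl group by methyl with retention (MeMgBr, CuI, THF, −78 °C) gives 31.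

**Step 2.**
- What may go wrong: insufficient enantioselectivity of the esterase for this pair of substituents (methyl against silylpropargyl).
- Fallback (from 3, back at 6): catalytic reductive desymmetrisation. Enantioselective hydrosilylation of one of the two ester groups with a dinuclear zinc catalyst (ZnEt2, a chiral pipecolinol-derived tetradentate phenol ligand, a hydrosilane, then dilute acid) gives 6 directly and makes steps 2 and 3 unnecessary. No new compound is made.

## Further compounds

F1 | step 13 | (4S)-4-[(2S,4Z)-1-{[tert-butyldiphenylsilyl]oxy}-2-methyl-5-(trimethylsilyl)pent-4-en-2-yl]-3-methylcyclohex-2-en-1-one | O=C1CC[C@H]([C@@](C)(CO[Si](c2ccccc2)(c2ccccc2)C(C)(C)C)C/C=C\[Si](C)(C)C)C(C)=C1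
F2 | step 13 | (3R,4S)-4-[(2S,4Z)-1-{[tert-butyldiphenylsilyl]oxy}-2-methyl-5-(trimethylsilyl)pent-4-en-2-yl]-3-ethenyl-3-methylcyclohexan-1-one | O=C1CC[C@H]([C@@](C)(CO[Si](c2ccccc2)(c2ccccc2)C(C)(C)C)C/C=C\[Si](C)(C)C)[C@@](C)(C=C)C1
F3 | step 12 | (5E,7S,9Z)-7-{[(tert-butyldiphenylsilyl)oxy]methyl}-5,7-dimethyl-1-(phenylselanyl)-10-(trimethylsilyl)deca-5,9-dien-3-one | O=C(CC[Se]c1ccccc1)C/C(C)=C/[C@@](C)(CO[Si](c1ccccc1)(c1ccccc1)C(C)(C)C)C/C=C\[Si](C)(C)C
F4 | step 12 | 2-[(2E,4S,6Z)-4-{[(tert-butyldiphenylsilyl)oxy]methyl}-2,4-dimethyl-7-(trimethylsilyl)hepta-2,6-dien-1-yl]-2-[2-(phenylselanyl)ethyl]-1,3-dioxolane | c1ccccc1[Se]CCC1(OCCO1)C/C(C)=C/[C@@](C)(CO[Si](c1ccccc1)(c1ccccc1)C(C)(C)C)C/C=C\[Si](C)(C)C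
F5 | step 17 | (1S,4aS,5S,8aR)-1-(but-3-en-1-yl)-5-{[(tert-butyldiphenylsilyl)oxy]methyl}-5,8a-dimethyl-4a,5,6,7,8,8a-hexahydronaphthalen-2(1H)-one | O=C1C=C[C@@H]2[C@@](C)(CO[Si](c3ccccc3)(c3ccccc3)C(C)(C)C)CCC[C@@]2(C)[C@@H]1CCC=C
F6 | step 17 | (1R,4aS,5S,8aS)-1-(but-3-en-1-yl)-5-{[(tert-butyldiphenylsilyl)oxy]methyl}-5,8a-dimethyl-2-methylidene-1,2,4a,5,6,7,8,8a-octahydronaphthalene | C=C1C=C[C@@H]2[C@@](C)(CO[Si](c3ccccc3)(c3ccccc3)C(C)(C)C)CCC[C@@]2(C)[C@@H]1CCC=C
F7 | step 17 | 4-[(1R,4aS,5S,8aS)-5-{[(tert-butyldiphenylsilyl)oxy]methyl}-5,8a-dimethyl-2-methylidene-1,2,4a,5,6,7,8,8a-octahydronaphthalen-1-yl]butan-2-one | C=C1C=C[C@@H]2[C@@](C)(CO[Si](c3ccccc3)(c3ccccc3)C(C)(C)C)CCC[C@@]2(C)[C@@H]1CCC(C)=O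
F8 | step 19 | methyl 5-[(1R,4aS,5S,8aS)-5-{[(tert-butyldiphenylsilyl)oxy]methyl}-5,8a-dimethyl-2-methylidene-1,2,4a,5,6,7,8,8a-octahydronaphthalen-1-yl]pent-2-ynoate | C=C1C=C[C@@H]2[C@@](C)(CO[Si](c3ccccc3)(c3ccccc3)C(C)(C)C)CCC[C@@]2(C)[C@@H]1CCC#CC(=O)OC
F9 | step 19 | methyl (2Z)-5-[(1R,4aS,5S,8aS)-5-{[(tert-butyldiphenylsilyl)oxy]methyl}-5,8a-dimethyl-2-methylidene-1,2,4a,5,6,7,8,8a-octahydronaphthalen-1-yl]-3-(phenylsulfanyl)pent-2-enoate | C=C1C=C[C@@H]2[C@@](C)(CO[Si](c3ccccc3)(c3ccccc3)C(C)(C)C)CCC[C@@]2(C)[C@@H]1CC/C(Sc4ccccc4)=C/C(=O)OC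
F0 | step 2 | none | none
A1 | alternative 1 | 1-diazo-4-(3-hydroxy-2,6-dimethylphenyl)butan-2-one | [N-]=[N+]=CC(=O)CCc1c(C)ccc(O)c1C
A2 | alternative 1 | (4aR)-1,4a-dimethyl-4a,5,7,8-tetrahydronaphthalene-2,6-dione | O=C1CCC2=C(C)C(=O)C=C[C@@]2(C)C1
A3 | alternative 2 | (4S,6R)-6-[(1Z)-3-{[tert-butyl(dimethyl)silyl]oxy}-2-methylprop-1-en-1-yl]-4-methyl-4-[(2-methyl-1,3-dioxolan-2-yl)methyl]oxan-2-one | O=C1C[C@](C)(CC2(C)OCCO2)C[C@@H](O1)/C=C(/C)CO[Si](C)(C)C(C)(C)C
A4 | alternative 2 | (1S,2S,6S)-2-{[(tert-butyldimethylsilyl)oxy]methyl}-2,6-dimethyl-6-[(2-methyl-1,3-dioxolan-2-yl)methyl]cyclohex-3-ene-1-carboxylic acid | OC(=O)[C@@H]1[C@@](C)(CO[Si](C)(C)C(C)(C)C)C=CC[C@@]1(C)CC2(C)OCCO2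
A5 | alternative 3 | methyl (2E)-3-[(1S,2S,3S)-3-{[(tert-butyldimethylsilyl)oxy]methyl}-1,3-dimethyl-2-(3-oxopropyl)cyclohexyl]prop-2-enoate | O=CCC[C@@H]1[C@@](C)(CO[Si](C)(C)C(C)(C)C)CCC[C@@]1(C)/C=C/C(=O)OC
A6 | alternative 3 | methyl [(1S,4aS,5S,8aR)-5-{[(tert-butyldimethylsilyl)oxy]methyl}-5,8a-dimethyl-2-oxodecahydronaphthalen-1-yl]acetate | O=C1CC[C@@H]2[C@@](C)(CO[Si](C)(C)C(C)(C)C)CCC[C@@]2(C)[C@@H]1CC(=O)OC
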